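The vessel under discussion is a stirred flask of constant volume in which substrate and reagent meet, and the meeting opened with what stood on the table.

| flask | substrate | reagent | temperature | remark | time |
|---|---|---|---|---|---|
| north-east | 10 mM | 5 mM | 30 °C | run made earlier |  |
| south-west | 10 mM | 2.5 mM | 41 °C | run made earlier |  |
| east | 10 mM | 3.8 mM | 30 °C | run made earlier |  |
| maple | 10 mM | 5.00 mM | 35 °C | everything together at the start | 10 h |
| birch | 10 mM | 5.00 mM (fed, over 8.0 h) | 35 °C | all else is in the flask from the start; the feed brings no volume worth counting | 10 h |
| oak | 10 mM (fed, over 8.0 h) | 5.00 mM | 35 °C | all else is in the flask from the start; the feed brings no volume worth counting | 10 h |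
| cedar | 10 mM | 5.00 mM (fed, over 8.0 h) |  | the addition at 15 °C, then warmed to 35 °C; the feed brings no volume worth counting | 10 h |

| run | time / h | target / % |
|---|---|---|
| north-east | 2.00 | 7.1 |
| north-east | 4.00 | 9.7 |
| north-east | 6.00 | 10.9 |
| north-east | 8.00 | 12.7 |
| north-east | 10.0 | 11.4 |
| south-west | 0.500 | 4.4 |
| south-west | 1.50 | 6.7 |
| south-west | 3.00 | 8.2 |
| south-west | 4.00 | 10.9 |
| south-west | 6.00 | 10.2 |
| east | 0.500 | 2.7 |
| east | 0.833 | 5.7 |
| east | 1.50 | 5.5 |
| east | 3.00 | 6.3 |
| east | 6.00 | 6.8 |

(scatter of a reading: 1 percentage point)

- in percentages every species weighs as the substrate in it: one side product counts as two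
- for target the crystals are counted in
- as a solid, counted per litre of solution: crystals
- on the list of suspects stand: reagent <-> dormant form; substrate <-> tautomer; reagent + tautomer -> target; substrate + target -> side product; crystals <-> target; substrate + reagent -> isomer of the product

- the flask with the highest amount of target, in percent of the substrate charged ("all alike" if they lie within 1.5 percentage points) (maple / birch / oak / cedar / all alike)
- final target, as a percentage of the substrate charged, in maple
- final target, as a percentage of the substrate charged, in birch
- final target, as a percentage of the substrate charged, in oak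
- final target, as a percentage of the substrate charged, in cedar

The chair noted that the list of suspects gives the reagent a dormant form and two ways to a product: with the tautomer to target, or with the substrate to isomer of the product. The kineticist therefore proposed one number, the reagent yield f, meaning mM of target found per mM of reagent charged. She set a mark at f = 0.5 and called it the crossing: there, half of the reagent charge stands as target, and the other half is elsewhere.

She read the level parts of the runs, each reading scattered by 1 percentage point. The north-east run from 6.00 h on gave f = 0.233, and the south-west run from 4.00 h on gave 0.422.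

A colleague objected that the east run, at the north-east temperature but with less reagent, reads a lower 0.163, so the south-west figure is no clean effect of temperature. She accepted this and kept her reckoning as rough.

Taking f along a straight line in temperature between those two readings, she reached 0.319 at 35 °C, the reagent yield carried forward. This stands below the crossing, and for maple it means 16.0% of target.

The forecast, entered separately, gave 16% for maple, 15% for birch, 18% for oak and 12% for cedar, and so named oak, on the ground that “Substrate feeding keeps substrate low, which slightly protects the target from side-product formation”.

The highest flask is birch, with 19.2% of target against 17.5% in maple, 17.3% in oak and 11.6% in cedar.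

    reagent ⇌ dormant form (K = 5.30, k = 7.00 × 10⁻⁴ s⁻¹, Ea = 93.0 kJ mol⁻¹, ΔH = −40.0 kJ mol⁻¹)
    substrate ⇌ tautomer (K = 0.880, k = 8.20 × 10⁻⁴ s⁻¹, Ea = 103 kJ mol⁻¹, ΔH = 17.0 kJ mol⁻¹)
    reagent + tautomer → target (k = 0.0820 M⁻¹ s⁻¹, Ea = 67.0 kJ mol⁻¹)
    substrate + target → side product (k = 0.0110 M⁻¹ s⁻¹, Ea = 55.0 kJ mol⁻¹)
    crystals ⇌ target, rate k5*(cs5 - [target]) while solid is left; crystals form when [target] > cs5 (solubility = 0.110 mM, k = 0.0130 s⁻¹)
    substrate + reagent → isomer of the product (k = 0.0610 M⁻¹ s⁻¹, Ea = 53.0 kJ mol⁻¹)
    (constants at 35 °C)

Birch ends with 17.9% of isomer of the product, less than the 25.6% in maple. Its reagent yield is 0.383, above the 0.319 carried forward but still short of the crossing. The neighbouring flask, like birch but kept at 50 °C, ends with 29.4% of target, which is a reagent yield of 0.587, past the crossing.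

Readings and results come from a simulation with made-up constants, and the scatter is random.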